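The vessel takes its free monomer over 3.0 h and then receives no more, so the questions concern the tail after the feed.

| flask | free monomer | initiator | remark | time |
|---|---|---|---|---|
| Friday's | 0.012 M (fed, over 3.0 h) | 0.40 mM | run made earlier |  |
| Thursday's | 0.012 M (fed, over 3.0 h) | 0.90 mM | run made earlier |  |
| Sunday's | 0.0060 M (fed, over 3.0 h) | 0.60 mM | run made earlier |  |
| flask | 0.012 M (fed, over 3.0 h) | 0.60 mM |  | 10 h |

| run | time / h | free monomer / % | monomer in chains / % |
|---|---|---|---|
| Friday's | 0.500 | 20 | 0 |
| Friday's | 1.50 | 39 | 10 |
| Friday's | 3.00 | 57 | 41 |
| Friday's | 4.00 | 40 | 59 |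
| Friday's | 6.00 | 24 | 76 |
| Thursday's | 0.500 | 15 | 0 |
| Thursday's | 0.833 | 24 | 2 |
| Thursday's | 1.50 | 38 | 17 |
| Thursday's | 3.00 | 42 | 59 |
| Thursday's | 6.00 | 10 | 88 |
| Sunday's | 1.33 | 37 | 4 |
| Sunday's | 2.50 | 55 | 26 |
| Sunday's | 4.00 | 39 | 64 |
| Sunday's | 5.00 | 29 | 74 |
| Sunday's | 6.00 | 18 | 82 |

(scatter of a reading: 2 percentage points)

- amounts and yields of monomer in chains count crystals too
- given per volume of solution although it is solid: crystals
- steps that have been proposed: free monomer + initiator -> living end + monomer in chains; free monomer + living end -> monomer in chains + living end; 2 living end -> dead end; crystals <-> monomer in chains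
- the reaction counts as stopped when no species that holds the free monomer changes by six tenths of a point or more over the second half of the time
- percentages count the whole charge, also what has not yet gone in

- which holds at 10 h: what has brought the reaction to rest, or that it has not come to rest (it is still moving / no working catalyst is left / all of the free monomer has reacted)
- part of the free monomer gone at 10 h
- the monomer in chains standing at 10 h, as a percentage of the free monomer charged

*What do the runs give for the tail?* Take a pseudo-first-order lifetime, the hours of a window divided by the natural log of the fall in the free-monomer fraction. From 3.00 h to 6.00 h, Friday's run gives 3.47 h and Thursday's 2.09 h.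

*And at 0.60 mM of initiator?* The two runs make the lifetime fall as initiator to the power 0.624, which gives 2.69 h for this flask.

*May that lifetime be run out to 10 h?* No. On Friday's run it lengthens from 2.82 h to 3.92 h, a read slope against time of 0.728, loose at a scatter of 2 percentage points.

*So what do you commit to?* In this flask the lifetime climbs from 1.60 h to 6.70 h. The tail lifetime, the hours from end of feed to the asked time over the log of the fall across them, is 3.56 h. From 48.9 % at end of feed, the geometric mean of the two runs, that leaves 6.85 %. The same climbing lifetime puts 20.1 % at 5.00 h, so the second half loses about 13 points against a mark of 0.6, and I say still moving.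

The forecast says it is still moving, with 93 % gone and 93 % in chains: “This fits living ends dying in pairs”.

The flask gives 90.6 % gone and 90.6 % in chains, and it is still moving, so the forecast stands. With all other amounts and the time held, the nearest initiator amounts at which conversion has moved 5 points are 0.384 mM below and 1.15 mM above. The flask's own tail lifetime, from 50.6 % to 9.44 %, is 4.17 h, longer than my figure.

    free monomer + initiator → living end + monomer in chains (k = 1.58 M⁻¹ min⁻¹)
    free monomer + living end → monomer in chains + living end, rate k2*[living end]*[free monomer] (k = 70.5 M⁻¹ min⁻¹)
    2 living end → dead end (k = 79.5 M⁻¹ min⁻¹)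
    crystals ⇌ monomer in chains, rate k4*(cs4 - [monomer in chains]) while solid is left; crystals form when [monomer in chains] > cs4 (solubility = 0.120 mM, k = 0.0797 min⁻¹)

At 0.0010 M of initiator the same power shortens this to 3.03 h, and from Thursday's 42 % it leaves 4.17 %. The computed neighbour keeps 5.3 %, with 94.7 % gone.

The runs stem from a simulated flask on assumed constants; the scatter is artificial.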